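(The numbers in the tables are calculated on assumed constants; scatter was added.)

Follow one molecule of free monomer through the flask and ask what its chance is, per minute, of going into a chain.

| flask | free monomer | initiator | remark | time |
|---|---|---|---|---|
| Wednesday's | 0.80 M | 3.5 mM | run made earlier |  |
| Monday's | 0.80 M | 23 mM | run made earlier |  |
| Tuesday's | 0.80 M | 140 mM | run made earlier |  |
| midnight | 0.80 M | 4.0 mM |  | 20 min |
| winter | 0.80 M | 12 mM |  | 20 min |
| dawn | 0.80 M | 40 mM |  | 20 min |
| autumn | 0.80 M | 120 mM |  | 20 min |

- Wednesday's (time / min: monomer in chains / %): 2.00: 1.1; 5.00: 1.9; 10.0: 3.5; 15.0: 5.0; 20.0: 6.9
- Monday's (time / min: monomer in chains / %): 1.50: 3.4; 3.00: 6.3; 6.00: 13.7; 10.0: 20.8; 20.0: 36.9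
- Tuesday's (time / min: monomer in chains / %): 4.00: 44.6; 8.00: 68.6; 12.0: 82.0; 15.0: 87.9; 20.0: 93.9

(standard deviation of a reading: 0.3 percentage points)

- the numbers in the tables scatter with a standard deviation of 0.3 percentage points
- "hardly changes" means that all values lie within two and a half points (for a concentration: within two and a half percent of the largest)

* amount of monomer in chains at the end, in percent of the free monomer charged for midnight, winter, dawn, autumn, in this order
* the course of these numbers from the first flask to the last (rises, then falls / falls, then rises / rises all the way / falls all the way / hardly changes)

If that chance holds steady through a run, free monomer decays exponentially (pseudo-first-order), and because the runs differ in their charge of initiator, I divide the chance by that charge. I call the result the catch constant: the chance per minute that one molecule of free monomer enters a chain, per unit of [initiator] charged. Monday's last reading gives it: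

catch constant = ln(1/(1 − share in chains)) / (time × charged [initiator]) = 1.00 /M/min

Wednesday's last reading gives 1.02 /M/min and Tuesday's 0.999 /M/min, with charges 40.0 times apart, so I commit to this one constant. Its inverse, divided by the charge, is my estimate of the mean life of free monomer in a flask, and I set these lives on a ladder against the run of 20 min:

autumn: life 8.33 min, in chains 90.9 %

dawn: life 25.0 min, in chains 55.1 %

winter: life 83.3 min, in chains 21.4 %

midnight: life 250 min, in chains 7.70 %

Autumn's life is shorter than the run, so I expect nearly all of its free monomer in chains by the end. Dawn's life is longer than the run, and I expect about half in chains there. In winter and midnight the estimated life is longer still, and the reckoned shares in chains are smaller.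

The forecast, holding that “the rate is first order in initiator”, gives 7.9 %, 21.5 %, 55.5 % and 91 %, and its course rises all the way; its midnight value stands above mine.

The flasks give 7.70 %, 21.4 %, 55.1 % and 91.0 %, and their course rises all the way.

    free monomer + initiator → living end + monomer in chains (k = 1.20 /M/min)
    free monomer + living end → monomer in chains + living end, rate k2*[living end]*[free monomer] (k = 0.990 /M/min)

In midnight, free monomer's half-life by the step with initiator, initiator held at its charge as if it never ran down, is 140 min, shorter than the 180 min by the step with living end at 20.0 min, a factor of 1.21. The catch constant puts midnight's half-life at 173 min, between the two, while after 10.0 min initiator stands at 0.00823 % of its charge and living end at 0.00400 M. For winter after 200 min, the same constant leaves 9.06 % of the free monomer, and the flask holds 9.27 %.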